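Cleistanthane numbering is used: ring B = C5–C10, ring C = C8, C9, C11–C14; C10 carries C20 (methyl) and the C1–C3 ester chain, C5 the isopropenyl group (C4), C14 the vinyl group.
Retrosynthesis: cut C8–OOH (phenol + singlet oxygen), then C14–vinyl (aryl triflate coupling), then C12–C13 of ring C (Dieckmann), then C6–C7 and C8–C9 of ring B together (Diels–Alder), which leaves a cyclohexenone.
Enabling feature: ring C atoms C11 and C12 can span C9 and C6, so C6=C12(OSi)–C11=C9 is a 2-silyloxy diene whose oxygen is the future phenol oxygen; an ynone adds across C6/C9, and the temporary C6–C12 bond is cut again because C6 is the vinylogous α-carbon of the new C14 ketone.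
Forward: cyclohexadienone → desymmetrising 1,4-addition → silyloxy diene → ring B by [4+2] → bridge opening and ring C by retro-Claisen/Dieckmann/aromatisation → vinyl group → dearomatising hydroperoxidation.
Stereochemistry: C5 and C10 come from the rhodium/(R)-BINAP addition; the bridgehead centres of the cycloadduct are erased later (stereoconvergent); C8 comes from face-selective attack of singlet oxygen.

Key step: step 7

Remark: compounds 5, 7 and 8 are racemic and 9 is achiral, so the first stereocentres are set in step 4; the sense of induction there is assigned by analogy with cyclohex-2-enone, and (S)-BINAP would be used if it proved opposite.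

Step 1
Reactants: 1 propanal; 2 pyrrolidine; 3 methyl acrylate
Product: 5 methyl 4-methyl-5-oxopentanoate (racemic), via enamine 4 (not isolated)
Conditions: 2, K2CO3, 0 °C; then 3, MeCN, 80 °C; then AcOH, H2O, 80 °C
Reagents that add atoms: water, O
Why: Stork enamine Michael addition, in which the pyrrolidine enamine of propanal adds through its β-carbon to methyl acrylate and hydrolysis returns the α-branched aldehyde; its stereocentre is racemic and is made prochiral in step 3.

Step 2
Reactants: 5 methyl 4-methyl-5-oxopentanoate; 6 methyl vinyl ketone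
Product: 8 methyl 3-(1-methyl-4-oxocyclohex-2-en-1-yl)propanoate (racemic), via Michael adduct 7 (not isolated)
Conditions: H2SO4 (cat.), toluene, 45 °C then 110 °C (Dean–Stark)
Reagents that add atoms: none
Why: Acid-catalysed Robinson annulation (Michael addition of the aldehyde enol, intramolecular aldol condensation) of an α,α-disubstituted aldehyde should give the 4,4-disubstituted cyclohexenone; the quaternary carbon is racemic and becomes prochiral in step 3.

Step 3
Reactants: 8 methyl 3-(1-methyl-4-oxocyclohex-2-en-1-yl)propanoate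
Product: 9 methyl 3-(1-methyl-4-oxocyclohexa-2,5-dien-1-yl)propanoate
Conditions: DDQ, dioxane, 100 °C
Reagents that add atoms: none
Why: DDQ dehydrogenation of a 4,4-disubstituted cyclohex-2-enone, which cannot aromatise, should give the cross-conjugated dienone with a mirror plane through C10 and C12.

Step 4
Reactants: 9 methyl 3-(1-methyl-4-oxocyclohexa-2,5-dien-1-yl)propanoate; 10 isopropenylboronic acid pinacol ester
Product: 11 methyl 3-[(1S,6R)-1-methyl-4-oxo-6-(prop-1-en-2-yl)cyclohex-2-en-1-yl]propanoate
Conditions: [RhCl(C2H4)2]2 (cat.), (R)-BINAP (cat.), KOH (0.3 equiv), dioxane/H2O, 40 °C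
Reagents that add atoms: none
Why: Hayashi–Miyaura rhodium-catalysed asymmetric 1,4-addition desymmetrises the dienone, because the (R)-BINAP–rhodium alkenyl species selects one face of one enantiotopic enone (C5) and should add anti to the larger propanoate chain on C10, which places the isopropenyl group cis to the C10 methyl group.

Step 5
Reactants: 11 methyl 3-[(1S,6R)-1-methyl-4-oxo-6-(prop-1-en-2-yl)cyclohex-2-en-1-yl]propanoate
Product: 12 methyl 3-[(1S,6R)-4-{[tert-butyl(dimethyl)silyl]oxy}-1-methyl-6-(prop-1-en-2-yl)cyclohexa-2,4-dien-1-yl]propanoate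
Conditions: TBSOTf, Et3N, CH2Cl2, 0 °C
Reagents that add atoms: tert-butyldimethylsilyl trifluoromethanesulfonate, CC(C)(C)[Si](C)(C)OS(=O)(=O)C(F)(F)F
Why: Soft enolisation of the enone can only remove a C6 proton (C10 is quaternary), so it should give the cross-conjugated 2-silyloxy diene C6=C12(OSi)–C11=C9 without touching the ester or the stereocentres.

Step 6
Reactants: 13 pent-1-yn-3-ol
Product: 14 pent-1-yn-3-one
Conditions: IBX, EtOAc, 75 °C
Reagents that add atoms: none
Why: IBX oxidation of a secondary propargylic alcohol should give the terminal ynone, which is used as a solution because it is volatile.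

Step 7
Reactants: 12 methyl 3-[(1S,6R)-4-{[tert-butyl(dimethyl)silyl]oxy}-1-methyl-6-(prop-1-en-2-yl)cyclohexa-2,4-dien-1-yl]propanoate; 14 pent-1-yn-3-one
Product: 15 methyl 3-[5-{[tert-butyl(dimethyl)silyl]oxy}-2-methyl-7-propanoyl-3-(prop-1-en-2-yl)bicyclo[2.2.2]octa-5,7-dien-2-yl]propanoate
Conditions: toluene, 60 °C, sealed tube
Reagents that add atoms: none
Why: Thermal normal-demand Diels–Alder cycloaddition: the HOMO of the 2-silyloxy diene C6=C12(OSi)–C11=C9 has its largest coefficient at C6 and pairs with the β-carbon C7 of the ynone, so C6–C7 and C9–C8 form suprafacially in one asynchronous event. The closest known reaction type is the Diels–Alder (double Michael) reaction of cyclohexenone-derived 2-silyloxy dienes with acrylates, enones and alkynes to give bicyclo[2.2.2]octenes. Ring B (C5–C10) is closed as a six-membered carbocycle by this intermolecular [4+2] closure, and the third bridge C11–C12 of the bicyclo[2.2.2]octadiene formed at the same time is a temporary ring that is opened in step 8. The two new stereocentres, the bridgeheads C6 and C9, should be set by approach of the ynone to the diene face opposite the isopropenyl group, but both are erased later (C6 becomes CH2, C9 becomes aromatic), so every facial isomer converges on the same product. The step needs "para" regioselectivity, secured by the C12 silyloxy donor and required because only then is C6 the vinylogous α-carbon of the C14 ketone, and it needs the diene to react in preference to the isopropenyl group, secured by its high-lying HOMO. The temperature is kept low so that the cycloadduct does not lose the C5–C10 bridge by retro-Diels–Alder (Alder–Rickert) fragmentation.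

Step 8
Reactants: 15 methyl 3-[5-{[tert-butyl(dimethyl)silyl]oxy}-2-methyl-7-propanoyl-3-(prop-1-en-2-yl)bicyclo[2.2.2]octa-5,7-dien-2-yl]propanoate
Product: 18 methyl 3-[(1R,2R)-5,7-dihydroxy-1,6-dimethyl-2-(prop-1-en-2-yl)-1,2,3,4-tetrahydronaphthalen-1-yl]propanoate, via bicyclic ketone 16 (not isolated), via ring-opened keto diester 17 (not isolated)
Conditions: NaOMe, MeOH, 0 to 50 °C, argon; then aq. HCl (1 M), 0 °C
Reagents that add atoms: none
Why: Methoxide frees the C12 ketone from its silyl enol ether and adds to it, the strained C6–C12 bond breaks in a vinylogous retro-Claisen (retro-Dieckmann) fragmentation because C6 leaves as the dienolate of the C14 enone (methanol supplies the methoxy group of 17), and the ethyl ketone enolate (C13) then closes ring C on the C12 ester by Dieckmann condensation; the other Claisen and aldol closures are reversible, whereas tautomerisation to the resorcinol is not, and it erases the bridgehead stereocentres.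

Step 9
Reactants: 18 methyl 3-[(1R,2R)-5,7-dihydroxy-1,6-dimethyl-2-(prop-1-en-2-yl)-1,2,3,4-tetrahydronaphthalen-1-yl]propanoate
Product: 20 methyl 3-[(1R,2R)-7-acetoxy-1,6-dimethyl-2-(prop-1-en-2-yl)-5-{[(trifluoromethyl)sulfonyl]oxy}-1,2,3,4-tetrahydronaphthalen-1-yl]propanoate, via monoacetate 19 (not isolated)
Conditions: Ac2O (1.0 equiv), pyridine, CH2Cl2, −20 °C; then Tf2O, 0 °C
Reagents that add atoms: acetic anhydride, CC(=O)OC(C)=O; trifluoromethanesulfonic anhydride, O=S(=O)(OS(=O)(=O)C(F)(F)F)C(F)(F)F
Why: The C12 phenol has only one ortho substituent and should be acetylated before the doubly ortho-substituted C14 phenol, which is then converted into its aryl triflate (selective phenol acylation, triflation).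

Step 10
Reactants: 20 methyl 3-[(1R,2R)-7-acetoxy-1,6-dimethyl-2-(prop-1-en-2-yl)-5-{[(trifluoromethyl)sulfonyl]oxy}-1,2,3,4-tetrahydronaphthalen-1-yl]propanoate; 21 tributyl(vinyl)stannane
Product: 23 methyl 3-[(1R,2R)-5-ethenyl-7-hydroxy-1,6-dimethyl-2-(prop-1-en-2-yl)-1,2,3,4-tetrahydronaphthalen-1-yl]propanoate, via vinyl aryl acetate 22 (not isolated)
Conditions: Pd(PPh3)4 (cat.), LiCl, dioxane, 100 °C; then K2CO3 (cat.), MeOH, 25 °C
Reagents that add atoms: none
Why: Stille cross-coupling of the aryl triflate with the vinylstannane (LiCl assists transmetalation) installs C15–C16 under neutral conditions that spare both esters, and catalytic methanolysis then removes the aryl acetate without changing the methyl ester.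

Step 11
Reactants: 23 methyl 3-[(1R,2R)-5-ethenyl-7-hydroxy-1,6-dimethyl-2-(prop-1-en-2-yl)-1,2,3,4-tetrahydronaphthalen-1-yl]propanoate
Product: 24 trigonochinene C, methyl 3-[(1R,2R,4aR)-5-ethenyl-4a-hydroperoxy-1,6-dimethyl-7-oxo-2-(prop-1-en-2-yl)-1,2,3,4,4a,7-hexahydronaphthalen-1-yl]propanoate
Conditions: O2, tetraphenylporphyrin (cat.), visible light, CH2Cl2/MeOH, 0 °C
Reagents that add atoms: dioxygen, O=O
Why: Dearomatising photooxygenation, in which singlet oxygen adds at C8 para to the phenol oxygen to give the 4-hydroperoxycyclohexa-2,5-dienone; the phenol should react faster than the 1,1-disubstituted and styrenic alkenes, and attack anti to the pseudo-axial propanoate chain on C10 (half-chair with the C10 methyl pseudo-equatorial) should place the hydroperoxide cis to the C10 methyl group.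

Compound list
1 | propanal | CCC=O | starting material
2 | pyrrolidine | C1CCNC1 | starting material
3 | methyl acrylate | C=CC(=O)OC | starting material
4 | 1-[(E)-prop-1-en-1-yl]pyrrolidine | C/C=C/N1CCCC1 | intermediate
5 | methyl 4-methyl-5-oxopentanoate (racemic) | COC(=O)CCC(C)C=O | intermediate
6 | methyl vinyl ketone (but-3-en-2-one) | CC(=O)C=C | starting material
7 | methyl 4-formyl-4-methyl-7-oxooctanoate (racemic) | COC(=O)CCC(C)(C=O)CCC(C)=O | intermediate
8 | methyl 3-(1-methyl-4-oxocyclohex-2-en-1-yl)propanoate (racemic) | COC(=O)CCC1(C)C=CC(=O)CC1 | intermediate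
9 | methyl 3-(1-methyl-4-oxocyclohexa-2,5-dien-1-yl)propanoate (achiral) | COC(=O)CCC1(C)C=CC(=O)C=C1 | intermediate
10 | 4,4,5,5-tetramethyl-2-(prop-1-en-2-yl)-1,3,2-dioxaborolane | CC(=C)B1OC(C)(C)C(C)(C)O1 | starting material
11 | methyl 3-[(1S,6R)-1-methyl-4-oxo-6-(prop-1-en-2-yl)cyclohex-2-en-1-yl]propanoate (isopropenyl cis to the ring methyl) | O=C1C[C@H](C(C)=C)[C@@](C)(CCC(=O)OC)C=C1 | intermediate
12 | methyl 3-[(1S,6R)-4-{[tert-butyl(dimethyl)silyl]oxy}-1-methyl-6-(prop-1-en-2-yl)cyclohexa-2,4-dien-1-yl]propanoate | CC(C)(C)[Si](C)(C)OC1=C[C@H](C(C)=C)[C@@](C)(CCC(=O)OC)C=C1 | intermediate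
13 | pent-1-yn-3-ol (racemic) | CCC(O)C#C | starting material
14 | pent-1-yn-3-one | CCC(=O)C#C | intermediate
15 | methyl 3-[5-{[tert-butyl(dimethyl)silyl]oxy}-2-methyl-7-propanoyl-3-(prop-1-en-2-yl)bicyclo[2.2.2]octa-5,7-dien-2-yl]propanoate (expected major facial isomer, ynone bridge anti to isopropenyl and methyl; configuration as in the SMILES) | CC(C)(C)[Si](C)(C)OC1=C[C@@H]2C(C(=O)CC)=C[C@H]1[C@H](C(C)=C)[C@@]2(C)CCC(=O)OC | intermediate
16 | methyl 3-[2-methyl-5-oxo-7-propanoyl-3-(prop-1-en-2-yl)bicyclo[2.2.2]oct-7-en-2-yl]propanoate (configuration as in the SMILES) | O=C1C[C@@H]2C(C(=O)CC)=C[C@H]1[C@H](C(C)=C)[C@@]2(C)CCC(=O)OC | intermediate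
17 | methyl 3-[6-(2-methoxy-2-oxoethyl)-1-methyl-5-propanoyl-2-(prop-1-en-2-yl)cyclohex-4-en-1-yl]propanoate (configuration as in the SMILES) | COC(=O)C[C@@H]1C(C(=O)CC)=CC[C@H](C(C)=C)[C@@]1(C)CCC(=O)OC | intermediate
18 | methyl 3-[(1R,2R)-5,7-dihydroxy-1,6-dimethyl-2-(prop-1-en-2-yl)-1,2,3,4-tetrahydronaphthalen-1-yl]propanoate | OC1=C(C)C(O)=CC2=C1CC[C@H](C(C)=C)[C@@]2(C)CCC(=O)OC | intermediate
19 | methyl 3-[(1R,2R)-7-acetoxy-5-hydroxy-1,6-dimethyl-2-(prop-1-en-2-yl)-1,2,3,4-tetrahydronaphthalen-1-yl]propanoate | OC1=C(C)C(OC(C)=O)=CC2=C1CC[C@H](C(C)=C)[C@@]2(C)CCC(=O)OC | intermediate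
20 | methyl 3-[(1R,2R)-7-acetoxy-1,6-dimethyl-2-(prop-1-en-2-yl)-5-{[(trifluoromethyl)sulfonyl]oxy}-1,2,3,4-tetrahydronaphthalen-1-yl]propanoate | FC(F)(F)S(=O)(=O)OC1=C(C)C(OC(C)=O)=CC2=C1CC[C@H](C(C)=C)[C@@]2(C)CCC(=O)OC | intermediate
21 | tributyl(vinyl)stannane | C=C[Sn](CCCC)(CCCC)CCCC | starting material
22 | methyl 3-[(1R,2R)-7-acetoxy-5-ethenyl-1,6-dimethyl-2-(prop-1-en-2-yl)-1,2,3,4-tetrahydronaphthalen-1-yl]propanoate | C=CC1=C(C)C(OC(C)=O)=CC2=C1CC[C@H](C(C)=C)[C@@]2(C)CCC(=O)OC | intermediate
23 | methyl 3-[(1R,2R)-5-ethenyl-7-hydroxy-1,6-dimethyl-2-(prop-1-en-2-yl)-1,2,3,4-tetrahydronaphthalen-1-yl]propanoate | C=CC1=C(C)C(O)=CC2=C1CC[C@H](C(C)=C)[C@@]2(C)CCC(=O)OC | intermediate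
24 | trigonochinene C, methyl 3-[(1R,2R,4aR)-5-ethenyl-4a-hydroperoxy-1,6-dimethyl-7-oxo-2-(prop-1-en-2-yl)-1,2,3,4,4a,7-hexahydronaphthalen-1-yl]propanoate | C=CC1=C(C)C(=O)C=C2[C@]1(OO)CC[C@H](C(=C)C)[C@@]2(C)CCC(=O)OC | target

Total step count: 11. Longest linear sequence: 10 (steps 1–5 and 7–11; step 6 is a one-step side branch).

Steps most likely to fail

Step 8. The enolate of the bicyclic ketone may undergo cycloreversion (loss of the C5–C10 bridge as an alkene) faster than the bridge is opened, or ring closure at C13 may stall under methoxide. The fallback sets out from 15 and comes back at 18. Aqueous HCl in THF hydrolyses the silyl enol ether to ketone 16. Ethanethiol and triethylamine then open the strained bridge under nearly neutral conditions to methyl 3-[6-(2-ethylsulfanyl-2-oxoethyl)-1-methyl-5-propanoyl-2-(prop-1-en-2-yl)cyclohex-4-en-1-yl]propanoate F7. Soft enolisation of the ethyl ketone with MgBr2·OEt2 and i-Pr2NEt in CH2Cl2 acylates C13 with the thioester, and the diketone aromatises to 18.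

Step 4. The catalyst may discriminate poorly between the methyl group and the propanoate chain on C10 (low diastereoselectivity), and a second addition to the remaining enone may occur. The fallback builds the two centres by enolate chemistry next to an existing stereocentre; it sets out from methyl acrylate 3 and commercial cyclohex-2-en-1-one F1 and comes back at 11. Copper-catalysed asymmetric conjugate addition of isopropenylmagnesium bromide (CuBr·SMe2, chiral ferrocenyl diphosphine) with trapping of the enolate by MeI gives (3S)-2-methyl-3-(prop-1-en-2-yl)cyclohexan-1-one F2. Thermodynamic Michael addition to 3 (t-BuOK cat., t-BuOH/THF) enters anti to the isopropenyl group and gives methyl 3-[(1R,6R)-1-methyl-2-oxo-6-(prop-1-en-2-yl)cyclohexyl]propanoate F3. IBX dehydrogenation on the only enolisable side gives methyl 3-[(1R,6R)-1-methyl-2-oxo-6-(prop-1-en-2-yl)cyclohex-3-en-1-yl]propanoate F4. Nucleophilic epoxidation (H2O2, K2CO3, MeOH) gives methyl 3-[3-methyl-2-oxo-4-(prop-1-en-2-yl)-7-oxabicyclo[4.1.0]heptan-3-yl]propanoate F5. Wharton transposition (N2H4·H2O, AcOH, MeOH, 0 °C) gives methyl 3-[(1S,6R)-4-hydroxy-1-methyl-6-(prop-1-en-2-yl)cyclohex-2-en-1-yl]propanoate F6, and MnO2 oxidation gives 11.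

Step 11. Singlet oxygen may attack both faces of C8 with little preference, and the isopropenyl group may undergo a competing ene reaction on long irradiation. The fallback accepts both epimers and recycles the wrong one; it sets out from 23 and comes back at 23. After separation of 24, the C8 epimer, methyl 3-[(1R,2R,4aS)-5-ethenyl-4a-hydroperoxy-1,6-dimethyl-7-oxo-2-(prop-1-en-2-yl)-1,2,3,4,4a,7-hexahydronaphthalen-1-yl]propanoate F8, is reduced with PPh3 to the quinol methyl 3-[(1R,2R,4aS)-5-ethenyl-4a-hydroxy-1,6-dimethyl-7-oxo-2-(prop-1-en-2-yl)-1,2,3,4,4a,7-hexahydronaphthalen-1-yl]propanoate F9. Zn in AcOH rearomatises F9 to 23, which is photooxygenated again at short conversion.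

Further compounds
F1 | step 4 | cyclohex-2-en-1-one | O=C1C=CCCC1
F2 | step 4 | (3S)-2-methyl-3-(prop-1-en-2-yl)cyclohexan-1-one (C2 epimers) | O=C1CCC[C@H](C(C)=C)C1C
F3 | step 4 | methyl 3-[(1R,6R)-1-methyl-2-oxo-6-(prop-1-en-2-yl)cyclohexyl]propanoate | O=C1CCC[C@H](C(C)=C)[C@@]1(C)CCC(=O)OC
F4 | step 4 | methyl 3-[(1R,6R)-1-methyl-2-oxo-6-(prop-1-en-2-yl)cyclohex-3-en-1-yl]propanoate | O=C1C=CC[C@H](C(C)=C)[C@@]1(C)CCC(=O)OC
F5 | step 4 | methyl 3-[3-methyl-2-oxo-4-(prop-1-en-2-yl)-7-oxabicyclo[4.1.0]heptan-3-yl]propanoate (epoxide epimers) | O=C1C2OC2C[C@H](C(C)=C)[C@@]1(C)CCC(=O)OC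
F6 | step 4 | methyl 3-[(1S,6R)-4-hydroxy-1-methyl-6-(prop-1-en-2-yl)cyclohex-2-en-1-yl]propanoate (carbinol epimers) | OC1C[C@H](C(C)=C)[C@@](C)(CCC(=O)OC)C=C1
F7 | step 8 | methyl 3-[6-(2-ethylsulfanyl-2-oxoethyl)-1-methyl-5-propanoyl-2-(prop-1-en-2-yl)cyclohex-4-en-1-yl]propanoate | CCSC(=O)C[C@@H]1C(C(=O)CC)=CC[C@H](C(C)=C)[C@@]1(C)CCC(=O)OC
F8 | step 11 | methyl 3-[(1R,2R,4aS)-5-ethenyl-4a-hydroperoxy-1,6-dimethyl-7-oxo-2-(prop-1-en-2-yl)-1,2,3,4,4a,7-hexahydronaphthalen-1-yl]propanoate | C=CC1=C(C)C(=O)C=C2[C@@]1(OO)CC[C@H](C(=C)C)[C@@]2(C)CCC(=O)OC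
F9 | step 11 | methyl 3-[(1R,2R,4aS)-5-ethenyl-4a-hydroxy-1,6-dimethyl-7-oxo-2-(prop-1-en-2-yl)-1,2,3,4,4a,7-hexahydronaphthalen-1-yl]propanoate | C=CC1=C(C)C(=O)C=C2[C@@]1(O)CC[C@H](C(=C)C)[C@@]2(C)CCC(=O)OC
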